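**Assumptions (one line):** catalyst and ligand antipodes in Steps 1, 4 and 7 are the ones that give the drawn configurations (I name the catalyst class, not a verified antipode); one step = one isolated intermediate.

**Locants used below:** cyclohexane C1–C6 (C6 carries the oxane, C2 = CHBr, C3 = CMeCl); C7 = oxane C-2, C8 = CH(OAc), C9 = CH2, C10 = CHBr, C11 = CMe2; β = the ring face bearing the C6–C7 bond, α = the opposite face.

## Retrosynthetic overview

- The trans-diequatorial C2-Br/C3-Cl pair goes on last, via a β-face bromonium ion opened by chloride (alkene → α-epoxide → bromohydrin → Br/Cl).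
- The oxane ring comes from 6-endo bromoetherification of a C7 tertiary alcohol onto the prenyl alkene (forms C11–O and C10–Br).
- C7 comes from Felkin–Anh methyl addition to an α-acetoxy ketone.
- Key disconnection C7–C8: an acyl radical and an α-acetoxyalkyl radical are joined at a chiral nickel centre (aldehyde + racemic 1-bromoalkyl acetate); this step also sets C8.
- Ring order: cyclohexene first (organocatalytic Diels–Alder), oxane second.

## Route

**Step 1**
Reactants: 1 isoprene; 2 acrolein
Product: 3 (S)-4-methylcyclohex-3-ene-1-carbaldehyde
Conditions: 5-benzyl-2,2,3-trimethylimidazolidin-4-one·HCl (10 mol %), MeOH–H2O 95:5, rt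
Reagents that add atoms: none
Why: Iminium-catalysed Diels–Alder reaction; isoprene gives the "para" adduct and the catalyst shields one face of the iminium, setting C6 (S) at roughly 90% ee (the minor enantiomer is removed later as diastereomers after the reagent-controlled Steps 4 and 7).

**Step 2**
Reactants: 4 4-methylpent-3-en-1-ol
Product: 5 4-methylpent-3-enal
Conditions: Dess–Martin periodinane, NaHCO3, CH2Cl2, 0 °C; used cold as a crude solution
Reagents that add atoms: none
Why: Buffered Dess–Martin oxidation gives the β,γ-unsaturated aldehyde without moving the alkene into conjugation.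

**Step 3**
Reactants: 5 4-methylpent-3-enal; 6 acetyl bromide
Product: 7 rac-1-bromo-4-methylpent-3-en-1-yl acetate
Conditions: AcBr, ZnBr2 (2 mol %), CH2Cl2, −20 → 0 °C
Reagents that add atoms: none beyond reactant 6 (which supplies the acetate and the bromine)
Why: Lewis-acid-catalysed addition of an acyl bromide across the aldehyde C=O (1-haloalkyl ester formation); the new centre is racemic and is converted stereoconvergently in Step 4.

**Step 4 (key step)**
Reactants: 3 (S)-4-methylcyclohex-3-ene-1-carbaldehyde; 7 rac-1-bromo-4-methylpent-3-en-1-yl acetate (1.5 equiv)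
Product: 8 (2R)-5-methyl-1-[(1S)-4-methylcyclohex-3-en-1-yl]-1-oxohex-4-en-2-yl acetate
Conditions: NiBr2·glyme (10 mol %), chiral bi(oxazoline) ligand (12 mol %), Ir[dF(CF3)ppy]2(dtbbpy)PF6 (1 mol %), quinuclidine (10 mol %), K3PO4, 1,4-dioxane, blue LEDs, 10 °C
Reagents that add atoms: none
Why: Proposed new method: the photo-generated quinuclidinium radical cation abstracts the formyl H of 3 to give an acyl radical that is captured by Ni, while Ni(I) abstracts Br from rac-7 to give a planar α-acetoxyalkyl radical (both enantiomers of 7 converge); recombination and C–C reductive elimination at the chiral Ni(III) centre, organised by ester C=O→Ni coordination, forms C7–C8 and sets C8 (R) under ligand control, with C6 untouched; the closest known reactions are HAT/Ni/photoredox aldehyde C–H alkylation with alkyl bromides, Ni-catalysed enantioconvergent couplings of racemic 1-bromoalkyl esters, and enantioselective Ni acyl cross-couplings of benzylic and α-heteroatom radicals.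

**Step 5**
Reactants: 8
Product: 9 (2R,3R)-2-hydroxy-6-methyl-2-[(1S)-4-methylcyclohex-3-en-1-yl]hept-5-en-3-yl acetate
Conditions: MeTi(Oi-Pr)3 (from MeLi + ClTi(Oi-Pr)3), Et2O, −20 °C → rt
Reagents that add atoms: methyltitanium triisopropoxide, C[Ti](OC(C)C)(OC(C)C)OC(C)C (adds CH3)
Why: The non-chelating, ketone-selective methyltitanium reagent leaves the acetate alone and adds under polar Felkin–Anh control (C8–OAc anti to the incoming methyl), giving C7 (R); chelation control would give the wrong epimer, which is why the oxygen is carried as the acetate.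

**Step 6**
Reactants: 9
Product: 10 (2R,3R,5R)-5-bromo-2,6,6-trimethyl-2-[(1S)-4-methylcyclohex-3-en-1-yl]oxan-3-yl acetate
Conditions: Et2SBr·SbCl5Br (BDSB, 1.1 equiv), MeNO2, −25 °C, 10 min
Reagents that add atoms: bromodiethylsulfonium bromopentachloroantimonate, CC[S+](Br)CC.Br[Sb-](Cl)(Cl)(Cl)(Cl)Cl (adds Br)
Why: 6-endo bromoetherification with Markovnikov O-attack at C11 through a chair transition state (Br equatorial, cyclohexenyl equatorial, the smaller C7-methyl axial) sets C10 (R) with expected moderate dr; Br+ transfer between the two alkenes is reversible and only the prenyl bromonium has a strain-free six-membered closure, and the C8 acetate blocks 5-endo closure from O8.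

**Step 7**
Reactants: 10
Product: 11 (2R,3R,5R)-5-bromo-2,6,6-trimethyl-2-[(1R,3S,6S)-6-methyl-7-oxabicyclo[4.1.0]heptan-3-yl]oxan-3-yl acetate (epoxide on the α-face)
Conditions: Shi ketone (D-fructose-derived, 30 mol %), Oxone, K2CO3, Bu4NHSO4, MeCN–DMM / aq. buffer pH 10.5, 0 °C
Reagents that add atoms: Oxone (potassium peroxymonosulfate), [K+].[O-]S(=O)(=O)OO (adds O)
Why: Shi asymmetric epoxidation of the only remaining alkene; the dioxirane selects the face by reagent control (spiro transition state), giving the epoxide anti to the C6 substituent (C2 R, C3 S), which the substrate alone would not distinguish.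

**Step 8**
Reactants: 11
Product: 12 (2R,3R,5R)-5-bromo-2-[(1S,3R,4R)-4-bromo-3-hydroxy-4-methylcyclohexyl]-2,6,6-trimethyloxan-3-yl acetate
Conditions: HBr (33% in AcOH, 1.2 equiv), CH2Cl2, −40 °C, short reaction time
Reagents that add atoms: hydrogen bromide, Br (adds Br and H)
Why: Acid-mediated epoxide opening in which the trans-diaxial (Fürst–Plattner) and Markovnikov preferences coincide: bromide attacks the tertiary C3 from the β-face with inversion, giving axial 3β-Br and axial 2α-OH; the low temperature spares the tertiary ether and the acetate.

**Step 9**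
Reactants: 12
Product: 13 8-acetylcaespitol, (2R,3R,5R)-5-bromo-2-[(1S,3S,4S)-3-bromo-4-chloro-4-methylcyclohexyl]-2,6,6-trimethyloxan-3-yl acetate
Conditions: SOCl2, pyridine, CH2Cl2, −20 °C → rt; then MeCN, 60 °C to equilibrate any minor diaxial isomer
Reagents that add atoms: thionyl chloride, ClS(Cl)=O (adds Cl)
Why: Deoxychlorination with neighbouring-group participation: the chlorosulfite ionises with help from the antiperiplanar axial bromine to give a β-face bromonium ion, which chloride opens at the tertiary carbon from the α-face, so Br ends on C2 (inversion, S) and Cl on C3 (S), trans-diequatorial; any 2-chloro-3-bromo diaxial isomer from attack at C2 should convert to the same product by thermal diaxial→diequatorial 1,2-dihalide interchange, although that equilibrium may not lie far to the product side.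

## Compound list

1 | isoprene | C=CC(C)=C | starting material
2 | acrolein | C=CC=O | starting material
3 | (S)-4-methylcyclohex-3-ene-1-carbaldehyde | CC1=CC[C@H](CC1)C=O | intermediate
4 | 4-methylpent-3-en-1-ol | CC(C)=CCCO | starting material
5 | 4-methylpent-3-enal | CC(C)=CCC=O | intermediate
6 | acetyl bromide | CC(=O)Br | starting material
7 | rac-1-bromo-4-methylpent-3-en-1-yl acetate | CC(=O)OC(Br)CC=C(C)C | intermediate
8 | (2R)-5-methyl-1-[(1S)-4-methylcyclohex-3-en-1-yl]-1-oxohex-4-en-2-yl acetate | CC1=CC[C@H](CC1)C(=O)[C@H](OC(C)=O)CC=C(C)C | intermediate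
9 | (2R,3R)-2-hydroxy-6-methyl-2-[(1S)-4-methylcyclohex-3-en-1-yl]hept-5-en-3-yl acetate | CC1=CC[C@H](CC1)[C@@](C)(O)[C@H](OC(C)=O)CC=C(C)C | intermediate
10 | (2R,3R,5R)-5-bromo-2,6,6-trimethyl-2-[(1S)-4-methylcyclohex-3-en-1-yl]oxan-3-yl acetate | CC(=O)O[C@@H]1C[C@@H](Br)C(C)(C)O[C@]1(C)[C@@H]1CC=C(C)CC1 | intermediate
11 | (2R,3R,5R)-5-bromo-2,6,6-trimethyl-2-[(1R,3S,6S)-6-methyl-7-oxabicyclo[4.1.0]heptan-3-yl]oxan-3-yl acetate | CC(=O)O[C@@H]1C[C@@H](Br)C(C)(C)O[C@]1(C)[C@H]1CC[C@]2(C)O[C@@H]2C1 | intermediate
12 | (2R,3R,5R)-5-bromo-2-[(1S,3R,4R)-4-bromo-3-hydroxy-4-methylcyclohexyl]-2,6,6-trimethyloxan-3-yl acetate | CC(=O)O[C@@H]1C[C@@H](Br)C(C)(C)O[C@]1(C)[C@H]1CC[C@@](C)(Br)[C@H](O)C1 | intermediate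
13 | 8-acetylcaespitol | CC(=O)O[C@@H]1C[C@@H](Br)C(C)(C)O[C@]1(C)[C@H]1CC[C@](C)(Cl)[C@@H](Br)C1 | target

## Totals

Total steps: 9. Longest linear sequence: 8 (4 → 5 → 7 → 8 → 9 → 10 → 11 → 12 → 13).

## Steps most likely to fail, with fallbacks

1. **Step 4** (new asymmetric radical acyl coupling; the C8 selectivity, and the survival of 7 and of the allylic C–H bonds under HAT conditions, are untested). Fallback: couple 3 with achiral 5-bromo-2-methylpent-2-ene in the same acyl-radical/Ni manifold (known chemistry) to get the CH2 ketone, then set C8 separately by kinetic enolate hydroxylation with a chiral (camphorsulfonyl)oxaziridine and acetylation.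

2. **Step 5** (Felkin selectivity with an α-acetoxy ketone could be modest, or the acetate could be attacked). Fallback: work in the 8-epi series with the free α-hydroxy ketone, where chelation-controlled MeMgBr addition gives the same 7R centre; after oxane formation, correct C8 by oxidation to the oxan-3-one and L-Selectride reduction to the axial alcohol, then acetylate.

3. **Step 9** (elimination, or the wrong regiochemistry in opening the bromonium ion). Fallback: reverse the order of halogen entry on alkene 10: form the trans-diaxial chlorohydrin (trichloroisocyanuric acid, aq. acetone; Cl on C2, OH on C3), convert the tertiary alcohol to the bromide with TMSBr, and heat to drive the diaxial 2-chloro-3-bromo compound to 13 by 1,2-dihalide interchange. This depends on the same uncertain equilibrium.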